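**Assumptions.** The SMILES is read as the (1S,3E,7E) isomer. 1,3-Dihydroxyacetone is bought as its dimer, which reacts as the monomer. In step 11 the (S)-bisphosphine is assumed to give the (S)-carbinol; this is checked by Mosher esters on the first run, and the (R)-ligand is used if the sense is opposite.

## Retrosynthetic overview

1. Target ⇐ bis-silyl ether ⇐ sp3–sp2 Negishi union at the C4–C5 bond of the decadienyl chain: a homoallylic zinc reagent (cyclohexene plus six-carbon chain) and a (Z)-2-iodoallyl silyl ether carrying the butenolide carbinol.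
2. Right fragment: (Z)-vinyl iodide ⇐ α-iodination and Luche reduction of an (E)-enal ⇐ cross-metathesis ⇐ iridium-catalysed enantioselective C–H allylation of 4-(hydroxymethyl)butenolide, which sets the only stereocentre.
3. Left fragment: homoallylic iodide ⇐ zirconium-catalysed methylalumination and oxirane opening of a terminal alkyne ⇐ Negishi coupling of 2,6,6-trimethylcyclohexenyl triflate with a homopropargylzinc reagent.
4. Rings: the cyclohexene ring comes from 2-methylcyclohexanone and is only methylated. The butenolide is the only ring formed, first in the right-hand branch, by Wittig olefination and lactonisation of dihydroxyacetone.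

## Route

Step 1
Reactants: 1 2-methylcyclohexanone
Product: 3 2,6-dimethylcyclohexanone (cis/trans mixture), via lithium 6-methylcyclohex-1-en-1-olate 2 (not isolated)
Conditions: lithium diisopropylamide (1.05 equiv), THF, −78 °C; MeI, −78 °C to rt
Reagents that add atoms: iodomethane, CI
Why: Kinetic enolate alkylation at the less hindered C6; the minor 2,2-dimethyl isomer is carried on because it converges on 5 in step 2, and the uncontrolled stereocentres are erased in step 3.

Step 2
Reactants: 3 2,6-dimethylcyclohexanone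
Product: 5 2,2,6-trimethylcyclohexanone (racemic), via lithium 2,6-dimethylcyclohex-1-en-1-olate 4 (not isolated)
Conditions: lithium diisopropylamide (1.2 equiv), THF, −78 to 0 °C; MeI, 0 °C to rt
Reagents that add atoms: iodomethane, CI
Why: Enolate alkylation; 3 has only tertiary α-hydrogens, so the tetrasubstituted enolate forms and C-methylation builds the gem-dimethyl carbon, while a fourth methylation is slow for steric reasons.

Step 3
Reactants: 5 2,2,6-trimethylcyclohexanone
Product: 7 2,6,6-trimethylcyclohex-1-en-1-yl trifluoromethanesulfonate, via lithium 2,6,6-trimethylcyclohex-1-en-1-olate 6 (not isolated)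
Conditions: lithium diisopropylamide (1.2 equiv), THF, −78 to 0 °C; PhNTf2, 0 °C to rt
Reagents that add atoms: N-phenylbis(trifluoromethanesulfonimide), O=S(=O)(N(c1ccccc1)S(=O)(=O)C(F)(F)F)C(F)(F)F
Why: Enol triflate formation; the single α-hydrogen allows only the tetrasubstituted enolate, and O-sulfonylation gives the alkenyl triflate with the ring double bond in its final position.

Step 4
Reactants: 8 but-3-yn-1-ol
Product: 11 4-(trimethylsilyl)but-3-yn-1-ol, via dimagnesium alkynide alkoxide 9 (not isolated), via O,C-bis(trimethylsilyl) compound 10 (not isolated)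
Conditions: EtMgBr (2.2 equiv), THF, 0 °C to reflux; Me3SiCl (2.2 equiv), 0 °C to rt; 1 M aq. HCl
Reagents that add atoms: chlorotrimethylsilane, C[Si](C)(C)Cl
Why: C-silylation of a magnesium acetylide; both anionic sites are silylated and dilute acid cleaves only the labile O–Si bond, leaving the alkyne protected.

Step 5
Reactants: 11 4-(trimethylsilyl)but-3-yn-1-ol
Product: 12 (4-iodobut-1-yn-1-yl)trimethylsilane
Conditions: I2, PPh3, imidazole, CH2Cl2, 0 °C to rt
Reagents that add atoms: iodine, II
Why: Appel-type iodination (Garegg–Samuelsson conditions) by SN2 displacement on the primary alkoxyphosphonium ion.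

Step 6
Reactants: 12 (4-iodobut-1-yn-1-yl)trimethylsilane; 7 2,6,6-trimethylcyclohex-1-en-1-yl trifluoromethanesulfonate
Product: 14 trimethyl[4-(2,6,6-trimethylcyclohex-1-en-1-yl)but-1-yn-1-yl]silane, via homopropargylic zinc iodide 13 (not isolated)
Conditions: 12, Zn dust (activated), LiCl, THF, 40 °C; then 7, Pd2(dba)3 (2.5 mol%), SPhos (10 mol%), THF/NMP, 60 °C
Reagents that add atoms: none
Why: Negishi coupling; the primary alkylzinc transmetalates to the alkenylpalladium formed by oxidative addition of the triflate to zerovalent palladium, and the bulky electron-rich biarylphosphine drives both oxidative addition and reductive elimination at the tetrasubstituted alkenyl carbon.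

Step 7
Reactants: 14 trimethyl[4-(2,6,6-trimethylcyclohex-1-en-1-yl)but-1-yn-1-yl]silane
Product: 15 2-(but-3-yn-1-yl)-1,3,3-trimethylcyclohex-1-ene
Conditions: K2CO3 (0.2 equiv), MeOH, rt
Reagents that add atoms: none
Why: Methoxide-catalysed protodesilylation of the alkynylsilane; nothing else in the molecule is base-sensitive.

Step 8
Reactants: 15 2-(but-3-yn-1-yl)-1,3,3-trimethylcyclohex-1-ene; 16 oxirane
Product: 19 (E)-4-methyl-6-(2,6,6-trimethylcyclohex-1-en-1-yl)hex-3-en-1-ol, via (E)-alkenyldimethylalane 17 (not isolated), via lithium alkenyl(butyl)dimethylaluminate 18 (not isolated)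
Conditions: AlMe3 (2 equiv), Cp2ZrCl2 (25 mol%), CH2Cl2, 0 °C to rt; evaporate, hexane/THF, n-BuLi, −30 °C; oxirane, −30 °C to rt; 1 M aq. HCl, 0 °C
Reagents that add atoms: trimethylaluminium, C[Al](C)C
Why: Negishi zirconium-catalysed methylalumination adds methyl and aluminium syn, with methyl on the internal carbon, and the derived aluminate opens oxirane with retention, so the trisubstituted alkene is formed as the E isomer while the tetrasubstituted ring alkene is inert.

Step 9
Reactants: 19 (E)-4-methyl-6-(2,6,6-trimethylcyclohex-1-en-1-yl)hex-3-en-1-ol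
Product: 20 2-[(E)-6-iodo-3-methylhex-3-en-1-yl]-1,3,3-trimethylcyclohex-1-ene
Conditions: I2, PPh3, imidazole, CH2Cl2, 0 °C
Reagents that add atoms: iodine, II
Why: Appel-type iodination of the primary alcohol under buffered conditions that leave both alkenes untouched.

Step 10
Reactants: 21 1,3-dihydroxyacetone
Product: 23 4-(hydroxymethyl)furan-2(5H)-one, via methyl 4-hydroxy-3-(hydroxymethyl)but-2-enoate 22 (not isolated)
Conditions: Ph3P=CHCO2Me (1.05 equiv), CH2Cl2, rt, 16 h
Reagents that add atoms: methyl (triphenylphosphoranylidene)acetate, COC(=O)C=P(c1ccccc1)(c1ccccc1)c1ccccc1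
Why: Wittig olefination of the ketone gives an enoate that always has one hydroxymethyl group cis to the ester, so lactonisation closes the butenolide ring spontaneously.

Step 11
Reactants: 23 4-(hydroxymethyl)furan-2(5H)-one; 24 allyl acetate
Product: 26 (S)-4-(1-hydroxybut-3-en-1-yl)furan-2(5H)-one, via 5-oxo-2,5-dihydrofuran-3-carbaldehyde 25 (not isolated)
Conditions: [Ir(cod)Cl]2 (2.5 mol%), (S)-Cl,MeO-BIPHEP (5 mol%), 4-chloro-3-nitrobenzoic acid (10 mol%), Cs2CO3 (20 mol%), allyl acetate (3 equiv), THF, 90 °C, sealed tube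
Reagents that add atoms: none
Why: Proposed new method: enantioselective transfer-hydrogenative C–H allylation of a butenolide carbinol, a substrate class on which this chemistry has not been shown; the ortho-cyclometalated π-allyl iridium C,O-benzoate complex (trivalent iridium) formed in situ transfers its allyl group to the transient aldehyde 25 through a closed chair-like transition state inside the pocket of the (S)-biaryl bisphosphine, which sets the (S)-carbinol centre; alkoxide exchange with 23 releases 26, β-hydride elimination from the new primary alkoxide regenerates 25 and an iridium hydride, and deprotonation gives monovalent iridium that adds oxidatively to 24; the labile ene-dicarbonyl 25 never accumulates, its β,β-disubstituted C=C is a poor hydride acceptor, and the homoallylic product resists re-oxidation through olefin chelation; the closest known reaction type is the Krische iridium-catalysed carbonyl allylation of benzylic and simple allylic alcohols from the alcohol oxidation level with allyl acetate.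

Step 12
Reactants: 26 (S)-4-(1-hydroxybut-3-en-1-yl)furan-2(5H)-one
Product: 27 (S)-4-{1-[(tert-butyldimethylsilyl)oxy]but-3-en-1-yl}furan-2(5H)-one
Conditions: TBSCl, imidazole, DMF, rt
Reagents that add atoms: tert-butyldimethylsilyl chloride, CC(C)(C)[Si](C)(C)Cl
Why: Silyl ether formation under conditions too weakly basic to form a silyloxyfuran; it blocks vinylogous retro-aldol cleavage in the later basic step.

Step 13
Reactants: 27 (S)-4-{1-[(tert-butyldimethylsilyl)oxy]but-3-en-1-yl}furan-2(5H)-one; 28 (E)-but-2-enal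
Product: 29 (S,E)-5-[(tert-butyldimethylsilyl)oxy]-5-(5-oxo-2,5-dihydrofuran-3-yl)pent-2-enal
Conditions: crotonaldehyde (5 equiv), RuCl2(=CH-C6H4-2-O-i-Pr)(H2IMes) (second-generation Hoveyda–Grubbs catalyst, 5 mol%), CH2Cl2, 40 °C
Reagents that add atoms: none
Why: Olefin cross-metathesis of the terminal alkene with excess crotonaldehyde gives the (E)-enal, while the trisubstituted electron-poor butenolide alkene does not take part.

Step 14
Reactants: 29 (S,E)-5-[(tert-butyldimethylsilyl)oxy]-5-(5-oxo-2,5-dihydrofuran-3-yl)pent-2-enal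
Product: 30 (S,Z)-5-[(tert-butyldimethylsilyl)oxy]-2-iodo-5-(5-oxo-2,5-dihydrofuran-3-yl)pent-2-enal
Conditions: I2 (1.5 equiv), K2CO3 (1.2 equiv), DMAP (20 mol%), THF/H2O 1:1, rt, dark
Reagents that add atoms: iodine, II
Why: Amine-catalysed α-iodination of an enal (Baylis–Hillman-type addition of DMAP, iodination of the enolate, elimination) gives the (Z)-α-iodoenal with iodine cis to the chain, and the β,β-disubstituted butenolide does not add DMAP.

Step 15
Reactants: 30 (S,Z)-5-[(tert-butyldimethylsilyl)oxy]-2-iodo-5-(5-oxo-2,5-dihydrofuran-3-yl)pent-2-enal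
Product: 31 (S,Z)-4-{1-[(tert-butyldimethylsilyl)oxy]-5-hydroxy-4-iodopent-3-en-1-yl}furan-2(5H)-one
Conditions: NaBH4, CeCl3·7H2O, MeOH, −78 to −40 °C
Reagents that add atoms: none
Why: Luche reduction; 1,2-reduction of the aldehyde is fast at low temperature and leaves the lactone, the vinyl iodide and the alkene geometry unchanged.

Step 16
Reactants: 31 (S,Z)-4-{1-[(tert-butyldimethylsilyl)oxy]-5-hydroxy-4-iodopent-3-en-1-yl}furan-2(5H)-one
Product: 32 (S,Z)-4-{1,5-bis[(tert-butyldimethylsilyl)oxy]-4-iodopent-3-en-1-yl}furan-2(5H)-one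
Conditions: TBSCl, imidazole, DMF, rt
Reagents that add atoms: tert-butyldimethylsilyl chloride, CC(C)(C)[Si](C)(C)Cl
Why: Silyl ether formation removes the acidic hydroxyl proton so the organozinc in step 17 is not quenched.

Step 17
Reactants: 20 2-[(E)-6-iodo-3-methylhex-3-en-1-yl]-1,3,3-trimethylcyclohex-1-ene; 32 (S,Z)-4-{1,5-bis[(tert-butyldimethylsilyl)oxy]-4-iodopent-3-en-1-yl}furan-2(5H)-one
Product: 34 4-[(1S,3E,7E)-1-[(tert-butyldimethylsilyl)oxy]-4-{[(tert-butyldimethylsilyl)oxy]methyl}-8-methyl-10-(2,6,6-trimethylcyclohex-1-en-1-yl)deca-3,7-dien-1-yl]furan-2(5H)-one, via homoallylic zinc iodide 33 (not isolated)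
Conditions: 20 (1.3 equiv), Zn dust (activated), LiCl, THF, 40 °C; then 32, Pd(dppf)Cl2 (5 mol%), THF, rt to 40 °C
Reagents that add atoms: none
Why: Negishi sp3–sp2 coupling replaces iodine with retention of alkene geometry, so the new chain ends up cis to the carbinol chain, and the base-free conditions spare the butenolide and the carbinol centre.

Step 18
Reactants: 34 bis-silyl ether from step 17
Product: 35 4-[(1S,3E,7E)-1-hydroxy-4-(hydroxymethyl)-8-methyl-10-(2,6,6-trimethylcyclohex-1-en-1-yl)deca-3,7-dien-1-yl]furan-2(5H)-one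
Conditions: HF·pyridine, pyridine, THF, 0 °C to rt
Reagents that add atoms: none
Why: Buffered fluoride desilylation cleaves both silyl ethers without base, so the lactone, the alkenes and the stereocentre are unaffected.

## Compound list

1 | 2-methylcyclohexanone (racemic) | CC1CCCCC1=O | starting material
2 | lithium 6-methylcyclohex-1-en-1-olate | CC1CCCC=C1O[Li] | intermediate
3 | 2,6-dimethylcyclohexanone (cis/trans mixture) | CC1CCCC(C)C1=O | intermediate
4 | lithium 2,6-dimethylcyclohex-1-en-1-olate | CC1CCCC(C)=C1O[Li] | intermediate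
5 | 2,2,6-trimethylcyclohexanone (racemic) | CC1CCCC(C)(C)C1=O | intermediate
6 | lithium 2,6,6-trimethylcyclohex-1-en-1-olate | CC1=C(O[Li])C(C)(C)CCC1 | intermediate
7 | 2,6,6-trimethylcyclohex-1-en-1-yl trifluoromethanesulfonate | CC1=C(OS(=O)(=O)C(F)(F)F)C(C)(C)CCC1 | intermediate
8 | but-3-yn-1-ol | C#CCCO | starting material
9 | bromomagnesium 4-(bromomagnesio)but-3-yn-1-olate | Br[Mg]C#CCCO[Mg]Br | intermediate
10 | trimethyl{[4-(trimethylsilyl)but-3-yn-1-yl]oxy}silane | C[Si](C)(C)C#CCCO[Si](C)(C)C | intermediate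
11 | 4-(trimethylsilyl)but-3-yn-1-ol | C[Si](C)(C)C#CCCO | intermediate
12 | (4-iodobut-1-yn-1-yl)trimethylsilane | C[Si](C)(C)C#CCCI | intermediate
13 | [4-(trimethylsilyl)but-3-yn-1-yl]zinc iodide | C[Si](C)(C)C#CCC[Zn]I | intermediate
14 | trimethyl[4-(2,6,6-trimethylcyclohex-1-en-1-yl)but-1-yn-1-yl]silane | CC1=C(CCC#C[Si](C)(C)C)C(C)(C)CCC1 | intermediate
15 | 2-(but-3-yn-1-yl)-1,3,3-trimethylcyclohex-1-ene | CC1=C(CCC#C)C(C)(C)CCC1 | intermediate
16 | oxirane (ethylene oxide) | C1CO1 | starting material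
17 | dimethyl[(E)-2-methyl-4-(2,6,6-trimethylcyclohex-1-en-1-yl)but-1-en-1-yl]alane | CC1=C(CC/C(C)=C/[Al](C)C)C(C)(C)CCC1 | intermediate
18 | lithium butyldimethyl[(E)-2-methyl-4-(2,6,6-trimethylcyclohex-1-en-1-yl)but-1-en-1-yl]aluminate | [Li+].CCCC[Al-](C)(C)/C=C(C)/CCC1=C(C)CCCC1(C)C | intermediate
19 | (E)-4-methyl-6-(2,6,6-trimethylcyclohex-1-en-1-yl)hex-3-en-1-ol | CC1=C(CC/C(C)=C/CCO)C(C)(C)CCC1 | intermediate
20 | 2-[(E)-6-iodo-3-methylhex-3-en-1-yl]-1,3,3-trimethylcyclohex-1-ene | CC1=C(CC/C(C)=C/CCI)C(C)(C)CCC1 | intermediate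
21 | 1,3-dihydroxyacetone | OCC(=O)CO | starting material
22 | methyl 4-hydroxy-3-(hydroxymethyl)but-2-enoate | COC(=O)C=C(CO)CO | intermediate
23 | 4-(hydroxymethyl)furan-2(5H)-one | OCC1=CC(=O)OC1 | intermediate
24 | allyl acetate | CC(=O)OCC=C | starting material
25 | 5-oxo-2,5-dihydrofuran-3-carbaldehyde | O=CC1=CC(=O)OC1 | intermediate
26 | (S)-4-(1-hydroxybut-3-en-1-yl)furan-2(5H)-one | C=CC[C@H](O)C1=CC(=O)OC1 | intermediate
27 | (S)-4-{1-[(tert-butyldimethylsilyl)oxy]but-3-en-1-yl}furan-2(5H)-one | C=CC[C@H](O[Si](C)(C)C(C)(C)C)C1=CC(=O)OC1 | intermediate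
28 | (E)-but-2-enal (crotonaldehyde) | C/C=C/C=O | starting material
29 | (S,E)-5-[(tert-butyldimethylsilyl)oxy]-5-(5-oxo-2,5-dihydrofuran-3-yl)pent-2-enal | O=C/C=C/C[C@H](O[Si](C)(C)C(C)(C)C)C1=CC(=O)OC1 | intermediate
30 | (S,Z)-5-[(tert-butyldimethylsilyl)oxy]-2-iodo-5-(5-oxo-2,5-dihydrofuran-3-yl)pent-2-enal | O=C/C(I)=C/C[C@H](O[Si](C)(C)C(C)(C)C)C1=CC(=O)OC1 | intermediate
31 | (S,Z)-4-{1-[(tert-butyldimethylsilyl)oxy]-5-hydroxy-4-iodopent-3-en-1-yl}furan-2(5H)-one | OC/C(I)=C/C[C@H](O[Si](C)(C)C(C)(C)C)C1=CC(=O)OC1 | intermediate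
32 | (S,Z)-4-{1,5-bis[(tert-butyldimethylsilyl)oxy]-4-iodopent-3-en-1-yl}furan-2(5H)-one | CC(C)(C)[Si](C)(C)OC/C(I)=C/C[C@H](O[Si](C)(C)C(C)(C)C)C1=CC(=O)OC1 | intermediate
33 | [(E)-4-methyl-6-(2,6,6-trimethylcyclohex-1-en-1-yl)hex-3-en-1-yl]zinc iodide | CC1=C(CC/C(C)=C/CC[Zn]I)C(C)(C)CCC1 | intermediate
34 | 4-[(1S,3E,7E)-1-[(tert-butyldimethylsilyl)oxy]-4-{[(tert-butyldimethylsilyl)oxy]methyl}-8-methyl-10-(2,6,6-trimethylcyclohex-1-en-1-yl)deca-3,7-dien-1-yl]furan-2(5H)-one | CC1=C(CC/C(C)=C/CC/C(=C\C[C@H](O[Si](C)(C)C(C)(C)C)C2=CC(=O)OC2)CO[Si](C)(C)C(C)(C)C)C(C)(C)CCC1 | intermediate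
35 | 4-[(1S,3E,7E)-1-hydroxy-4-(hydroxymethyl)-8-methyl-10-(2,6,6-trimethylcyclohex-1-en-1-yl)deca-3,7-dien-1-yl]furan-2(5H)-one | CC1=C(CC/C(C)=C/CC/C(=C\C[C@H](O)C2=CC(=O)OC2)CO)C(C)(C)CCC1 | target

## Step count and risks

Total steps: 18. Longest linear sequence: 9 (steps 1, 2, 3, 6, 7, 8, 9, 17, 18; the line of steps 10 to 18 is equally long).

**Step 11, the proposed new method, is the most likely to fail.** The iridium hydride may reduce the butenolide C=C, the transient aldehyde 25 may decompose under the carbonate base, or the enantioselectivity may be low on this electron-poor carbinol. The fallback uses known chemistry, sets out from 23 and comes back at 26. Oxidation of 23 with MnO2 (CH2Cl2, rt) gives aldehyde 25, now filtered and used at once. Allylboronic acid pinacol ester with 5 mol% of the chiral phosphoric acid (S)-TRIP in toluene at −30 °C (Brønsted-acid-catalysed allylboration, no metal, aldehyde oxidation level) gives (S)-4-{1-[(4,4,5,5-tetramethyl-1,3,2-dioxaborolan-2-yl)oxy]but-3-en-1-yl}furan-2(5H)-one F5. F5 is hydrolysed on work-up to 26.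

**Step 6 is the second risk.** Oxidative addition and reductive elimination at the tetrasubstituted, doubly flanked alkenyl triflate 7 may be too slow, leading to protodezincation of 13. The fallback reverses the polarity, sets out from 5 and comes back at 14:
- Condensation of 5 with 2,4,6-triisopropylbenzenesulfonohydrazide (cat. HCl, THF) gives N'-(2,2,6-trimethylcyclohexylidene)-2,4,6-triisopropylbenzenesulfonohydrazide F1.
- A Shapiro reaction (n-BuLi, 2.2 equiv, THF/TMEDA, −78 to 0 °C) gives (2,6,6-trimethylcyclohex-1-en-1-yl)lithium F2.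
- F2 opens oxirane 16 to give 2-(2,6,6-trimethylcyclohex-1-en-1-yl)ethan-1-ol F3.
- I2/PPh3/imidazole converts F3 into 2-(2-iodoethyl)-1,3,3-trimethylcyclohex-1-ene F4.
- Alkylation of lithium (trimethylsilyl)acetylide with F4 in THF/DMPU gives 14.

**Step 14 is the third risk.** Aqueous carbonate may open the lactone or trigger elimination of the silyloxy group through the enal dienolate, and the iodoenal is light-sensitive. The fallback builds the haloalkene by olefination instead, sets out from 27 and comes back at 34: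
- Ozonolysis of 27 (O3, CH2Cl2, −78 °C; PPh3) gives (S)-3-[(tert-butyldimethylsilyl)oxy]-3-(5-oxo-2,5-dihydrofuran-3-yl)propanal F6.
- Wittig reaction of F6 with 2-bromo-2-(triphenylphosphoranylidene)acetaldehyde (toluene, 60 °C) gives (S,Z)-2-bromo-5-[(tert-butyldimethylsilyl)oxy]-5-(5-oxo-2,5-dihydrofuran-3-yl)pent-2-enal F7.
- Luche reduction gives (S,Z)-4-{4-bromo-1-[(tert-butyldimethylsilyl)oxy]-5-hydroxypent-3-en-1-yl}furan-2(5H)-one F8.
- TBSCl/imidazole gives (S,Z)-4-{4-bromo-1,5-bis[(tert-butyldimethylsilyl)oxy]pent-3-en-1-yl}furan-2(5H)-one F9.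
- Negishi coupling of F9 with zinc reagent 33 (Pd2(dba)3, SPhos, THF, 50 °C) gives 34.

Further compounds
F1 | step 6 | N'-(2,2,6-trimethylcyclohexylidene)-2,4,6-triisopropylbenzenesulfonohydrazide (racemic) | CC1CCCC(C)(C)C1=NNS(=O)(=O)c1c(C(C)C)cc(C(C)C)cc1C(C)C
F2 | step 6 | (2,6,6-trimethylcyclohex-1-en-1-yl)lithium | [Li]C1=C(C)CCCC1(C)C
F3 | step 6 | 2-(2,6,6-trimethylcyclohex-1-en-1-yl)ethan-1-ol | CC1=C(CCO)C(C)(C)CCC1
F4 | step 6 | 2-(2-iodoethyl)-1,3,3-trimethylcyclohex-1-ene | CC1=C(CCI)C(C)(C)CCC1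
F5 | step 11 | (S)-4-{1-[(4,4,5,5-tetramethyl-1,3,2-dioxaborolan-2-yl)oxy]but-3-en-1-yl}furan-2(5H)-one | C=CC[C@H](OB1OC(C)(C)C(C)(C)O1)C1=CC(=O)OC1
F6 | step 14 | (S)-3-[(tert-butyldimethylsilyl)oxy]-3-(5-oxo-2,5-dihydrofuran-3-yl)propanal | O=CC[C@H](O[Si](C)(C)C(C)(C)C)C1=CC(=O)OC1
F7 | step 14 | (S,Z)-2-bromo-5-[(tert-butyldimethylsilyl)oxy]-5-(5-oxo-2,5-dihydrofuran-3-yl)pent-2-enal | O=C/C(Br)=C/C[C@H](O[Si](C)(C)C(C)(C)C)C1=CC(=O)OC1
F8 | step 14 | (S,Z)-4-{4-bromo-1-[(tert-butyldimethylsilyl)oxy]-5-hydroxypent-3-en-1-yl}furan-2(5H)-one | OC/C(Br)=C/C[C@H](O[Si](C)(C)C(C)(C)C)C1=CC(=O)OC1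
F9 | step 14 | (S,Z)-4-{4-bromo-1,5-bis[(tert-butyldimethylsilyl)oxy]pent-3-en-1-yl}furan-2(5H)-one | CC(C)(C)[Si](C)(C)OC/C(Br)=C/C[C@H](O[Si](C)(C)C(C)(C)C)C1=CC(=O)OC1
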